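**Plan**

1. Locants: the cyclohexane keeps carvone numbering (C1 spiro C–O, C2 CH–CH3, C3 CH–OH, C5 CH–C(CH3)2OH, C6 spiro quaternary C). Cage atoms are Ca (CH2 on C1), Cb (quaternary C–CH3), Cc (orthoester C), Cd (CH–CH3), Ce (lactone α-CH), Cf (O–CH), Cg (methyl ketal C).
2. Cuts: the orthoester is opened to a δ-lactone (the two O–Cc bonds from C1–O and from the Cg oxygen). The six-membered ring O–Cc–Cb–Cd–Ce–Cf is then cut at Cd–Ce and O–Cf. This is possible because Cc is a carboxyl carbon whose oxygen sits 1,4 to Cd, and Ce/Cf are the α/β carbons of the fused γ-lactone (a butenolide retron).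
3. Fragments: a β-keto carboxylate (C1…Cd, from (R)-carvone) and a 3-phosphono-5-menthyloxy-5-methylbutenolide (Ce, Cf, Cg). One operation rejoins both bonds: carboxylate oxa-Michael addition at Cf, then intramolecular Horner–Wadsworth–Emmons (HWE) olefination of Ce onto the Cd ketone.
4. Ring order forward: cyclohexane (carvone) → spiro γ-lactone (sets Cb, then opened) → δ-lactone fused to the butenolide (key step) → tetrahydrofuran and dioxolane of the orthoester → Cd=Ce hydrogenation → spiro δ-lactone.
5. Stereochemistry: C5 of carvone relays to C6, C1, C2, C3 and Cb by substrate control; Cf comes from the menthyloxy auxiliary; Cc and Cg from ring fusion in the cage closure; Cd and Ce from exo-face hydrogenation of the cage.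

Key step: step 16

Remark: the menthyl pseudo-ester 25 is assumed to be separable from its C5 epimer (crystallisation or chromatography); the unwanted epimer equilibrates under the acid conditions of its formation and can be recycled.

Step 1
Reactants: 1 (R)-(−)-carvone; 2 ethyl formate
Product: 3 (5S)-6-(hydroxymethylene)carvone
Conditions: NaH, cat. EtOH, THF, 0 °C → rt; aq. HCl
Reagents that add atoms: none
Why: Claisen-type formylation at C6, the only enolisable α-carbon of the enone; the product rests as the chelated enol, so no stereocentre is set.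

Step 2
Reactants: 3 (5S)-6-(hydroxymethylene)carvone; 4 tert-butyl acrylate
Product: 5 C6-quaternary keto aldehyde (propanoate chain trans to isopropenyl)
Conditions: DBU (cat.), MeCN, 0 °C → rt
Reagents that add atoms: none
Why: Michael addition of the β-keto aldehyde enolate; the acrylate should approach C6 anti to the C5 isopropenyl group, which puts the chain trans and the formyl group cis to it (sets C6).

Step 3
Reactants: 5 C6-quaternary keto aldehyde
Product: 6 primary alcohol of 5
Conditions: NaBH4, MeOH/CH2Cl2, −78 °C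
Reagents that add atoms: none
Why: chemoselective hydride reduction; the aldehyde should react well before the hindered, conjugated ketone.

Step 4
Reactants: 6 primary alcohol of 5
Product: 7 TBS ether of 6
Conditions: t-BuMe2SiCl, imidazole, DMF, rt
Reagents that add atoms: tert-butyldimethylsilyl chloride, CC(C)(C)[Si](C)(C)Cl
Why: standard silylation of the neopentyl primary alcohol, which also blocks retro-aldol loss of formaldehyde.

Step 5
Reactants: 7 TBS ether of 6; 8 ethyl 2-(bromomethyl)acrylate
Product: 9 tertiary allylic alcohol (C1–OH cis to CH2OTBS)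
Conditions: In powder, THF/sat. aq. NH4Cl, rt
Reagents that add atoms: none
Why: Barbier allylation; the allylindium reagent should add 1,2 to the enone carbonyl from the face opposite the pseudo-axial CH2OTBS on C6, placing Ca trans and the new hydroxyl cis to that group (sets C1).

Step 6
Reactants: 9 tertiary allylic alcohol
Product: 10 2,3-epoxy alcohol (epoxide cis to C1–OH)
Conditions: VO(acac)2 (cat.), t-BuOOH, CH2Cl2, 0 °C → rt
Reagents that add atoms: tert-butyl hydroperoxide, CC(C)(C)OO
Why: hydroxyl-directed epoxidation; the vanadate ester of the tertiary allylic alcohol should deliver oxygen to C2=C3 on the face of the OH (sets C3) and leave the isopropenyl and acrylate alkenes alone.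

Step 7
Reactants: 10 2,3-epoxy alcohol
Product: 11 epoxy spiro α-methylene-γ-lactone
Conditions: LiN(SiMe3)2, THF, −78 → 0 °C
Reagents that add atoms: none
Why: alkoxide-driven lactonisation (acyl substitution on the ethyl ester); the cis epoxy alkoxide cannot open the epoxide from the rear, and the tert-butyl ester is inert.

Step 8
Reactants: 11 epoxy spiro α-methylene-γ-lactone
Product: 12 C3 ketone (C2–CH3 cis to the lactone oxygen)
Conditions: BF3·OEt2 (cat.), CH2Cl2, −78 °C
Reagents that add atoms: none
Why: Meinwald rearrangement; the epoxide should open at tertiary C2 while the antiperiplanar axial hydrogen on C3 shifts to C2 on the face opposite the leaving oxygen (sets C2), and the acylated oxygen on C1 disfavours a pinacol-type shift.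

Step 9
Reactants: 12 C3 ketone
Product: 13 C3 alcohol (OH cis to C2–CH3)
Conditions: NaBH4, CeCl3·7H2O, MeOH, −78 °C
Reagents that add atoms: none
Why: Luche reduction; hydride should add to the C3 ketone from the face opposite the axial C2 methyl, giving the equatorial alcohol (sets C3) without conjugate reduction of the methylene lactone or epimerisation at C2.

Step 10
Reactants: 13 C3 alcohol
Product: 14 C3 triethylsilyl ether
Conditions: Et3SiCl, imidazole, DMF, rt
Reagents that add atoms: chlorotriethylsilane, CC[Si](CC)(CC)Cl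
Why: standard silylation of the secondary alcohol, needed before the later oxidation.

Step 11
Reactants: 14 C3 triethylsilyl ether; 15 acetaldehyde
Product: 17 aldol lactone (quaternary Cb with CH3 and CH(OH)CH3), via lithium lactone enolate 16 (not isolated)
Conditions: LiBH(s-Bu)3, THF, −78 °C; then CH3CHO, −78 °C; aq. NH4Cl
Reagents that add atoms: none
Why: reductive aldol (conjugate hydride addition to the methylene lactone, then aldol); acetaldehyde should attack the enolate on the lactone face flanked by C2–H rather than by the quaternary C6 (sets Cb), and the carbinol configuration is irrelevant because it is oxidised later.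

Step 12
Reactants: 17 aldol lactone
Product: 18 tertiary alcohol (C5 side chain C(CH3)2OH)
Conditions: Co(acac)2 (cat.), PhSiH3, O2 (1 atm), THF/i-PrOH, rt; aq. Na2S2O3
Reagents that add atoms: dioxygen, O=O
Why: Mukaiyama hydration; Markovnikov hydrogen-atom transfer to the isopropenyl group, now the only alkene, followed by oxygen capture should give the tertiary alcohol.

Step 13
Reactants: 18 tertiary alcohol
Product: 20 lithium β-keto carboxylate, via lithium hydroxy carboxylate 19 (not isolated)
Conditions: LiOH·H2O (1.05 equiv), THF/MeOH/H2O, 45 °C; evaporate and dry azeotropically; then n-Pr4N[RuO4] (cat.), NMO, 4 Å MS, MeCN, rt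
Reagents that add atoms: lithium hydroxide, [Li+].[OH-]
Why: saponification of the γ-lactone (tert-butyl ester and silyl ethers should survive) followed by Ley–Griffith oxidation of the only secondary alcohol; the product is kept as its lithium salt so that it neither relactonises nor decarboxylates.

Step 14
Reactants: 21 tert-butyl diethylphosphonoacetate; 22 methylglyoxal
Product: 23 tert-butyl 2-(diethoxyphosphoryl)-4-oxopent-2-enoate
Conditions: piperidine (cat.), AcOH (cat.), toluene, 50 °C, azeotropic removal of water (22 used as 40% aqueous solution)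
Reagents that add atoms: none
Why: Knoevenagel condensation at the aldehyde carbon of methylglyoxal; the alkene geometry does not matter because it equilibrates in the next step.

Step 15
Reactants: 23 tert-butyl 2-(diethoxyphosphoryl)-4-oxopent-2-enoate; 24 (1R,2S,5R)-(−)-menthol
Product: 25 (5S)-3-(diethoxyphosphoryl)-5-methyl-5-[(1R,2S,5R)-menthyloxy]furan-2(5H)-one
Conditions: TsOH·H2O (cat.), toluene, 90 °C, Dean–Stark; separation of the C5 epimers
Reagents that add atoms: none
Why: acidolysis of the tert-butyl ester, ring closure of the cis keto acid to the 5-hydroxybutenolide and acid-catalysed acetal exchange with menthol (pseudo-ester formation); the C5 epimers are diastereomers and interconvert through the acyloxycarbenium ion, so the (5S) epimer can be collected.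

Step 16
Reactants: 20 lithium β-keto carboxylate; 25 (5S)-3-(diethoxyphosphoryl)-5-methyl-5-[(1R,2S,5R)-menthyloxy]furan-2(5H)-one
Product: 27 unsaturated δ-lactone fused to the menthyloxy γ-lactone, via lithium phosphonate carbanion 26 (not isolated)
Conditions: LiCl, 4 Å MS, MeCN/THF, 0 → 40 °C
Reagents that add atoms: none
Why: Proposed new method: the carboxylate oxygen should add reversibly to Cf, the β-carbon of the butenolide, which is activated by both the lactone carbonyl and the geminal phosphonate; the resulting lithium phosphonoacetate carbanion at Ce then attacks the Cd methyl ketone held five atoms away and expels lithium diethyl phosphate, forming O–Cf and Cd=Ce in one operation. The closest known reaction types are tandem oxa-Michael/HWE annulations of hydroxy carbonyl compounds with vinyl phosphonates or vinyl phosphonium salts, and the intramolecular HWE synthesis of unsaturated lactones from phosphonoacetate esters of keto alcohols. The δ-lactone ring is closed by carbanion addition to the ketone carbonyl in a six-membered exo mode, followed by syn elimination of phosphate. The only new stereocentre, Cf, is controlled by the menthyloxy-bearing C5 of 25: the carboxylate should enter anti to the alkoxy group, as is usual for 5-alkoxybutenolides. The step needs O-attack at Cf by the carboxylate rather than by the tertiary alcohols, and olefination rather than reversal; the carboxylate is the only anionic nucleophile, and the irreversible olefination removes the α-hydrogen at Ce, so the β-acyloxy lactone can no longer revert by elimination. No external base is required because the negative charge ends on the phosphate.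

Step 17
Reactants: 27 unsaturated δ-lactone fused to the menthyloxy γ-lactone
Product: 31 cage orthoester acid with Cd=Ce double bond, via bis-silyl ether 28 (not isolated), via cage tert-butyl ester 29 (not isolated), via cage silyl ester 30 (not isolated)
Conditions: Me3SiOTf (excess), 2,6-lutidine, CH2Cl2, −78 → 0 °C; pH 7 buffer
Reagents that add atoms: trimethylsilyl trifluoromethanesulfonate, C[Si](C)(C)OS(=O)(=O)C(F)(F)F
Why: Proposed new method: after silylation of both tertiary alcohols, O-silylation of the δ-lactone carbonyl should make Cc electrophilic so that the C1–O–SiMe3 oxygen closes the tetrahydrofuran to a silyl orthoester; silyl triflate then ionises the menthyloxy group at Cg, which is captured from the rear by the silyloxy oxygen on Cc to close the dioxolane with inversion at Cg and release menthyl silyl ether, while the tert-butyl ester is cleaved to the silyl ester at 0 °C; the closest known reaction types are the silyl triflate-catalysed conversion of lactones into cyclic orthoesters with bis-silylated diols and the Lewis-acid substitution of 5-alkoxy-γ-lactones, and the configurations at Cc and Cg are fixed by cis ring fusion.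

Step 18
Reactants: 31 cage orthoester acid with Cd=Ce double bond
Product: 32 saturated cage orthoester acid
Conditions: H2 (50 bar), Rh/Al2O3 (5 wt% Rh), EtOAc, rt
Reagents that add atoms: none
Why: heterogeneous hydrogenation with syn addition; Ce is already tied to Cg through the γ-lactone on the face of the two-atom O–Cg bridge, so both hydrogens can only arrive from the face of the one-atom oxygen bridge, which sets Ce and places the Cd methyl cis to the Cb methyl (sets Cd).

Step 19
Reactants: 32 saturated cage orthoester acid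
Product: 34 chermebilaene B, via seco hydroxy acid 33 (not isolated)
Conditions: HF·pyridine, pyridine, THF, 0 °C → rt
Reagents that add atoms: none
Why: buffered fluoride desilylation of the three silyl ethers; the freed δ-hydroxy acid carries a quaternary carbon in its tether and should lactonise under the mildly acidic conditions to the spiro δ-lactone without touching the orthoester.

**Compound list**

1 | (R)-(−)-carvone | CC1=CC[C@@H](C(C)=C)CC1=O | starting material
2 | ethyl formate | CCOC=O | starting material
3 | (5S)-6-(hydroxymethylene)carvone | CC1=CC[C@@H](C(C)=C)C(=CO)C1=O | intermediate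
4 | tert-butyl acrylate | C=CC(=O)OC(C)(C)C | starting material
5 | C6-quaternary keto aldehyde, tert-butyl propanoate chain trans and formyl cis to isopropenyl | CC1=CC[C@@H](C(C)=C)[C@](C=O)(CCC(=O)OC(C)(C)C)C1=O | intermediate
6 | primary alcohol of 5 (CH2OH cis to isopropenyl) | CC1=CC[C@@H](C(C)=C)[C@](CO)(CCC(=O)OC(C)(C)C)C1=O | intermediate
7 | TBS ether of 6 | CC1=CC[C@@H](C(C)=C)[C@](CO[Si](C)(C)C(C)(C)C)(CCC(=O)OC(C)(C)C)C1=O | intermediate
8 | ethyl 2-(bromomethyl)acrylate | C=C(CBr)C(=O)OCC | starting material
9 | tertiary allylic alcohol, C1–OH cis to CH2OTBS, C1 bearing CH2C(=CH2)CO2Et | CC1=CC[C@@H](C(C)=C)[C@](CO[Si](C)(C)C(C)(C)C)(CCC(=O)OC(C)(C)C)[C@]1(O)CC(=C)C(=O)OCC | intermediate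
10 | 2,3-epoxy alcohol, epoxide cis to C1–OH | C[C@]1(O2)[C@@H]2C[C@@H](C(C)=C)[C@](CO[Si](C)(C)C(C)(C)C)(CCC(=O)OC(C)(C)C)[C@]1(O)CC(=C)C(=O)OCC | intermediate
11 | epoxy spiro α-methylene-γ-lactone | C[C@]1(O3)[C@@H]3C[C@@H](C(C)=C)[C@](CO[Si](C)(C)C(C)(C)C)(CCC(=O)OC(C)(C)C)[C@]12CC(=C)C(=O)O2 | intermediate
12 | C3 ketone, C2–CH3 cis to the lactone oxygen | C[C@H]1C(=O)C[C@@H](C(C)=C)[C@](CO[Si](C)(C)C(C)(C)C)(CCC(=O)OC(C)(C)C)[C@]12CC(=C)C(=O)O2 | intermediate
13 | C3 alcohol, OH cis to C2–CH3 | C[C@H]1[C@@H](O)C[C@@H](C(C)=C)[C@](CO[Si](C)(C)C(C)(C)C)(CCC(=O)OC(C)(C)C)[C@]12CC(=C)C(=O)O2 | intermediate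
14 | C3 triethylsilyl ether of 13 | C[C@H]1[C@@H](O[Si](CC)(CC)CC)C[C@@H](C(C)=C)[C@](CO[Si](C)(C)C(C)(C)C)(CCC(=O)OC(C)(C)C)[C@]12CC(=C)C(=O)O2 | intermediate
15 | acetaldehyde | CC=O | starting material
16 | lithium enolate of the α-methyl spiro lactone | C[C@H]1[C@@H](O[Si](CC)(CC)CC)C[C@@H](C(C)=C)[C@](CO[Si](C)(C)C(C)(C)C)(CCC(=O)OC(C)(C)C)[C@]12CC(C)=C([O-])O2.[Li+] | intermediate
17 | aldol lactone, quaternary Cb with CH3 and CH(OH)CH3 (carbinol epimers) | C[C@H]1[C@@H](O[Si](CC)(CC)CC)C[C@@H](C(C)=C)[C@](CO[Si](C)(C)C(C)(C)C)(CCC(=O)OC(C)(C)C)[C@]12C[C@](C)(C(C)O)C(=O)O2 | intermediate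
18 | tertiary alcohol, C5 side chain C(CH3)2OH | C[C@H]1[C@@H](O[Si](CC)(CC)CC)C[C@@H](C(C)(C)O)[C@](CO[Si](C)(C)C(C)(C)C)(CCC(=O)OC(C)(C)C)[C@]12C[C@](C)(C(C)O)C(=O)O2 | intermediate
19 | lithium hydroxy carboxylate (opened γ-lactone) | C[C@H]1[C@@H](O[Si](CC)(CC)CC)C[C@@H](C(C)(C)O)[C@](CO[Si](C)(C)C(C)(C)C)(CCC(=O)OC(C)(C)C)[C@]1(O)C[C@](C)(C(C)O)C(=O)[O-].[Li+] | intermediate
20 | lithium β-keto carboxylate (Cb with CH3, acetyl, CO2Li) | C[C@H]1[C@@H](O[Si](CC)(CC)CC)C[C@@H](C(C)(C)O)[C@](CO[Si](C)(C)C(C)(C)C)(CCC(=O)OC(C)(C)C)[C@]1(O)C[C@](C)(C(C)=O)C(=O)[O-].[Li+] | intermediate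
21 | tert-butyl diethylphosphonoacetate | CCOP(=O)(OCC)CC(=O)OC(C)(C)C | starting material
22 | methylglyoxal | CC(=O)C=O | starting material
23 | tert-butyl 2-(diethoxyphosphoryl)-4-oxopent-2-enoate | CCOP(=O)(OCC)C(=CC(C)=O)C(=O)OC(C)(C)C | intermediate
24 | (1R,2S,5R)-(−)-menthol | CC(C)[C@@H]1CC[C@@H](C)C[C@H]1O | starting material
25 | (5S)-3-(diethoxyphosphoryl)-5-methyl-5-[(1R,2S,5R)-menthyloxy]furan-2(5H)-one | CCOP(=O)(OCC)C1=C[C@@](C)(O[C@@H]2C[C@H](C)CC[C@H]2C(C)C)OC1=O | intermediate
26 | lithium phosphonate carbanion, oxa-Michael adduct of 20 to 25 (acyloxy trans to menthyloxy) | C[C@H]1[C@@H](O[Si](CC)(CC)CC)C[C@@H](C(C)(C)O)[C@](CO[Si](C)(C)C(C)(C)C)(CCC(=O)OC(C)(C)C)[C@]1(O)C[C@](C)(C(C)=O)C(=O)O[C@H]2[C-](P(=O)(OCC)OCC)C(=O)O[C@]2(C)O[C@@H]3C[C@H](C)CC[C@H]3C(C)C.[Li+] | intermediate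
27 | unsaturated δ-lactone (O–Cf, Cd=Ce) fused to the menthyloxy γ-lactone | C[C@H]1[C@@H](O[Si](CC)(CC)CC)C[C@@H](C(C)(C)O)[C@](CO[Si](C)(C)C(C)(C)C)(CCC(=O)OC(C)(C)C)[C@]1(O)C[C@]2(C)C(C)=C3C(=O)O[C@](C)(O[C@@H]4C[C@H](C)CC[C@H]4C(C)C)[C@H]3OC2=O | intermediate
28 | bis(trimethylsilyl) ether of 27 | C[C@H]1[C@@H](O[Si](CC)(CC)CC)C[C@@H](C(C)(C)O[Si](C)(C)C)[C@](CO[Si](C)(C)C(C)(C)C)(CCC(=O)OC(C)(C)C)[C@]1(O[Si](C)(C)C)C[C@]2(C)C(C)=C3C(=O)O[C@](C)(O[C@@H]4C[C@H](C)CC[C@H]4C(C)C)[C@H]3OC2=O | intermediate
29 | cage orthoester, tert-butyl ester, Cd=Ce | C[C@H]1[C@@H](O[Si](CC)(CC)CC)C[C@@H](C(C)(C)O[Si](C)(C)C)[C@](CO[Si](C)(C)C(C)(C)C)(CCC(=O)OC(C)(C)C)[C@]12C[C@]1(C)C(C)=C3C(=O)O[C@@]4(C)O[C@@]1(O[C@@H]34)O2 | intermediate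
30 | cage orthoester, trimethylsilyl ester, Cd=Ce | C[C@H]1[C@@H](O[Si](CC)(CC)CC)C[C@@H](C(C)(C)O[Si](C)(C)C)[C@](CO[Si](C)(C)C(C)(C)C)(CCC(=O)O[Si](C)(C)C)[C@]12C[C@]1(C)C(C)=C3C(=O)O[C@@]4(C)O[C@@]1(O[C@@H]34)O2 | intermediate
31 | cage orthoester acid, Cd=Ce | C[C@H]1[C@@H](O[Si](CC)(CC)CC)C[C@@H](C(C)(C)O[Si](C)(C)C)[C@](CO[Si](C)(C)C(C)(C)C)(CCC(=O)O)[C@]12C[C@]1(C)C(C)=C3C(=O)O[C@@]4(C)O[C@@]1(O[C@@H]34)O2 | intermediate
32 | saturated cage orthoester acid | C[C@H]1[C@@H](O[Si](CC)(CC)CC)C[C@@H](C(C)(C)O[Si](C)(C)C)[C@](CO[Si](C)(C)C(C)(C)C)(CCC(=O)O)[C@]12C[C@]1(C)[C@@H](C)[C@H]3C(=O)O[C@@]4(C)O[C@@]1(O[C@@H]34)O2 | intermediate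
33 | seco hydroxy acid (all silyl groups removed) | C[C@H]1[C@@H](O)C[C@@H](C(C)(C)O)[C@](CO)(CCC(=O)O)[C@]12C[C@]1(C)[C@@H](C)[C@H]3C(=O)O[C@@]4(C)O[C@@]1(O[C@@H]34)O2 | intermediate
34 | chermebilaene B | C[C@H]1[C@@H](O)C[C@@H](C(C)(C)O)[C@]2(CCC(=O)OC2)[C@]12C[C@]1(C)[C@@H](C)[C@H]3C(=O)O[C@@]4(C)O[C@@]1(O[C@@H]34)O2 | target

Total steps: 19. Longest linear sequence: 17 (steps 1–13 and 16–19).

**Steps most likely to fail**

Step 16. The oxa-Michael addition may not populate the adduct (reversal, or hindrance at the β-carbon next to the ketal centre), the β-keto carboxylate may lose CO2 before olefination, or the carboxylate may add on the wrong face. The fallback uses known reactions and sets out from 20. Silylation of both tertiary alcohols (Me3SiCl, imidazole, buffered aqueous work-up) should give the keto acid F1. Conjugate borylation and oxidation of 25 (B2pin2, CuCl, NaOt-Bu, MeOH; then NaBO3), expected anti to the menthyloxy group, should give the 4-hydroxy lactone F2. Yamaguchi esterification of F1 with F2 should give the phosphonoacetate ester F3. Intramolecular HWE olefination of F3 (LiCl, i-Pr2NEt, MeCN) should then close the δ-lactone to 28, where the route is rejoined; 28 is carried through the conditions of step 17.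

Step 17. Ionisation may take place at the allylic O–Cf bond instead of at the ketal carbon, the silyl orthoester may collapse back to a lactone before it captures Cg, or the orthoester may be hydrolysed on work-up. The fallback sets out from 27. Aqueous CF3CO2H in CH2Cl2 should remove the menthyl, tert-butyl and silyl groups and let the δ-hydroxy acid lactonise, giving the hemiketal polyol F4. Azeotropic dehydration with camphorsulfonic acid (benzene, 4 Å MS) should close the orthoester under thermodynamic control to the deprotected cage alkene F5. Hydrogenation of F5 under the conditions of step 18 should give 34 directly.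

Step 8. The Lewis acid may cause ring contraction or migration of a C1 substituent instead of the hydrogen shift, or epimerise C2 of the ketone. The fallback sets out from 11 and returns at 13. Radical reductive opening of the epoxide with Cp2TiCl (from Cp2TiCl2 and Mn dust, 2,4,6-collidine hydrochloride, 1,4-cyclohexadiene, THF) should cleave the C2–O bond to the tertiary radical and keep the C3–O bond. Hydrogen-atom transfer to C2 from the face opposite the axial CH2OTBS group should then give 13 in one step, without a new compound.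

**Further compounds**

F1 | step 16 | keto acid with both tertiary alcohols as trimethylsilyl ethers | C[C@H]1[C@@H](O[Si](CC)(CC)CC)C[C@@H](C(C)(C)O[Si](C)(C)C)[C@](CO[Si](C)(C)C(C)(C)C)(CCC(=O)OC(C)(C)C)[C@]1(O[Si](C)(C)C)C[C@](C)(C(C)=O)C(=O)O
F2 | step 16 | 3-(diethoxyphosphoryl)-4-hydroxy-5-methyl-5-menthyloxy-γ-butyrolactone (OH trans to menthyloxy) | CCOP(=O)(OCC)C1[C@H](O)[C@@](C)(O[C@@H]2C[C@H](C)CC[C@H]2C(C)C)OC1=O
F3 | step 16 | ester of F1 with F2 | C[C@H]1[C@@H](O[Si](CC)(CC)CC)C[C@@H](C(C)(C)O[Si](C)(C)C)[C@](CO[Si](C)(C)C(C)(C)C)(CCC(=O)OC(C)(C)C)[C@]1(O[Si](C)(C)C)C[C@](C)(C(C)=O)C(=O)O[C@H]2C(P(=O)(OCC)OCC)C(=O)O[C@]2(C)O[C@@H]3C[C@H](C)CC[C@H]3C(C)C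
F4 | step 17 | deprotected hemiketal polyol with closed spiro δ-lactone | C[C@H]1[C@@H](O)C[C@@H](C(C)(C)O)[C@]2(CCC(=O)OC2)[C@]1(O)C[C@]3(C)C(C)=C4C(=O)OC(C)(O)[C@H]4OC3=O
F5 | step 17 | deprotected cage orthoester with Cd=Ce double bond | C[C@H]1[C@@H](O)C[C@@H](C(C)(C)O)[C@]2(CCC(=O)OC2)[C@]12C[C@]1(C)C(C)=C3C(=O)O[C@@]4(C)O[C@@]1(O[C@@H]34)O2
F0 | step 8 | none | none
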